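(The earlier runs and the new flask are calculated from invented constants, noise included.)

In the larch run the target stands higher at 8.00 h than at 50.0 h, 23.3% against 16.0%. Something in this closed flask takes target away after it is made. Nobody read the isomer of the product, so take it as the taker.

in all of them: starting material 0.20 M
- maple: partner 0.21 M; reagent 0.22 M; run made earlier
- cedar: partner 0.21 M; reagent 0.27 M; run made earlier
- larch: partner 0.21 M; reagent 0.35 M; run made earlier
- theta: partner 0.210 M; reagent 0.200 M; time 4.0 d
- gamma: partner 0.210 M; reagent 0.300 M; time 4.0 d

- maple (time / h: target / %): 4.00: 9.2; 12.0: 13.3; 20.0: 11.9; 30.0: 10.7; 50.0: 9.3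
- cedar (time / h: target / %): 4.00: 12.4; 12.0: 17.4; 20.0: 15.7; 30.0: 13.5; 50.0: 12.0
- larch (time / h: target / %): 4.00: 16.1; 8.00: 23.3; 15.0: 22.2; 25.0: 19.1; 50.0: 16.0

(scatter of a reading: 0.5 percentage points)

- what was read earlier has a scatter of 0.5 percentage points, one standard deviation

- which of the two there is more of at the end, theta (isomer of the product / target)
- which of the two there is more of at the end, gamma (isomer of the product / target)
- how much target is there at the end, in percent of the starting material charged: theta
- how much target is there at the end, in percent of the starting material charged: gamma

Climb the time scales, fastest first.

1. Hours: the rise. Starting material, partner and reagent give target. The highest larch reading stands at 8.00 h, but it is one scattered reading, so read the peak only as lying between 4.00 h and 15.0 h. From 15.0 h on, treat the making as over.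

2. Tens of hours: the sag. Take the last larch reading as the plateau. The excess over it is 6.2 percentage points at 15.0 h and 3.1 points at 25.0 h. That fall gives a clock, the relaxation time: 14.4 h.

3. Go round again. By that clock, the last reading still holds 0.55 points of excess. Take it off. The plateau becomes 15.5% and the clock 16.3 h.

4. Back to time zero. Run the excess backwards along this clock. What it reaches at zero is the target that later left, so it stands for the isomer at the end. Over the plateau, that gives 1.10 for larch. The same two rounds give a plateau of 11.8% and 1.71 for cedar. For maple they give 8.89% and 0.936. The mean is 1.25. This is the hidden ratio, end isomer over end target. It is a rough reading: the three values spread from 0.936 to 1.71.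

5. Days: the end. The time 4.0 d is 5.89 clocks, so theta and gamma should sit on their plateaus. A straight line through the plateaus gives my target: 7.75% in theta and 13.1% in gamma. The ratio then puts the isomer at 9.69% and 16.4%. So I expect more isomer than target.

6. The forecast differs. It says target for theta and target for gamma, with 7.3% (6% to 8.6%) and 12.4% (10.8% to 14%). Its ground: “Target is then about 58% of the product at equilibrium”.

7. The flask gives isomer of the product for theta and isomer of the product for gamma. Target ends at 7.34% in theta and 12.7% in gamma.

    starting material + reagent → open intermediate (k = 0.370 /M/h)
    reagent + partner → second intermediate (k = 0.840 /M/h)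
    open intermediate + second intermediate → target (k = 26.0 /M/h)
    2 second intermediate → homo product (k = 1.30 /M/h)
    open intermediate → decomposed reagent (k = 0.150 /h)
    target ⇌ isomer of the product (K = 1.70, k = 0.0540 /h)
    open intermediate → side product (k = 0.520 /h)

In theta, isomer stands at 12.5% against 7.34% target, a ratio of 1.70. The hidden ratio 1.25, read from the runs, picked the same side with less isomer. The isomer leads because target turns into it: with that step taken away, theta ends at 19.8% target, not 7.34%. In the neighbour of gamma with 0.12 M of reagent, the ratio 1.25 times its 3.65% target gives 4.56% isomer, and that flask holds 6.19%.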